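**Retrosynthetic overview**

1. Target 19 ⇐ methyl addition to the C2 ketone of β-keto ester 18 ⇐ hydrogenation of enone 17. The enabling feature is ring B (C1, C2, C3, C4, C4a, C8a): its C2 carbinol sits β to the C1 ester and the quaternary C8a is attached to C1, so ring B is a masked acetoacetate annulation product.
2. 17 ⇐ one-flask amine-catalysed Michael/aldol condensation of the acyclic aldehyde–alkylidene acetoacetate 14: the C4a–C8a bond closes ring A first, the C3–C4 bond then closes ring B.
3. 14 ⇐ aldehyde-selective Wacker oxidation and Knoevenagel condensation on chloro ketone 11 ⇐ organocatalytic α-chlorination, Wittig olefination and conjugate reduction of aldehyde 7.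
4. 7 ⇐ alkyne hydration of enyne 6 ⇐ copper-catalysed enantioselective SN2′ alkynylation of geranyl phosphate 2 ⇐ geraniol 1.
5. Stereocentres: C5 by copper catalysis, C6 by amine catalysis, C4a and C8a together in the key step, C1 and C2 by substrate control in the last step.

Key step: step 9

Remark: bicyclic compounds carry the locants of the target (ring A = C4a, C5, C6, C7, C8, C8a; ring B = C1, C2, C3, C4, C4a, C8a), open-chain compounds their own chain locants; the named enantiomer of each chiral catalyst is the one predicted by the usual face model, and both enantiomers are assumed to be available.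

**Step 1**
Reactants: 1 geraniol
Product: 2 geranyl diethyl phosphate
Conditions: ClP(O)(OEt)2, pyridine, DMAP (cat.), CH2Cl2, 0 °C to rt
Reagents that add atoms: diethyl chlorophosphate, CCOP(=O)(Cl)OCC
Why: Phosphorylation of a primary allylic alcohol installs the leaving group needed for copper-catalysed SN2′ substitution without touching either alkene.

**Step 2**
Reactants: 2 geranyl diethyl phosphate; 3 ethynyltrimethylsilane
Product: 5 [(3S)-3-ethenyl-3,7-dimethyloct-6-en-1-yn-1-yl]trimethylsilane, via alkynylalane 4 (not isolated)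
Conditions: 3, i-Bu2AlH, Et3N (5 mol %), hexanes, 55 °C; then 2, CuCl2·2H2O (2 mol %), chiral sulfonate-bearing imidazolinium salt (NHC precursor, 2.5 mol %), THF, −30 °C; aqueous Rochelle salt
Reagents that add atoms: none
Why: Amine-promoted metalation of the terminal alkyne gives the alkynylalane, which should undergo NHC–copper-catalysed enantioselective SN2′ allylic substitution on the E-trisubstituted allylic phosphate (the reaction class used for methyl/homoprenyl/vinyl quaternary carbons from geranyl-type phosphates), the ligand enantiomer being chosen to give the (S)-quaternary centre.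

**Step 3**
Reactants: 5 [(3S)-3-ethenyl-3,7-dimethyloct-6-en-1-yn-1-yl]trimethylsilane
Product: 6 (3S)-3-ethenyl-3,7-dimethyloct-6-en-1-yne
Conditions: K2CO3, MeOH, rt
Reagents that add atoms: none
Why: Base-mediated protodesilylation of an alkynylsilane leaves the quaternary centre and both alkenes untouched.

**Step 4**
Reactants: 6 (3S)-3-ethenyl-3,7-dimethyloct-6-en-1-yne
Product: 7 (3R)-3-ethenyl-3,7-dimethyloct-6-enal
Conditions: [CpRu(MeCN)3]PF6 (3 mol %), 5,5′-bis(trifluoromethyl)-2,2′-bipyridine (3 mol %), NMP/H2O 4:1, 25–40 °C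
Reagents that add atoms: water, O
Why: Ruthenium-vinylidene-mediated anti-Markovnikov hydration of a terminal alkyne gives the aldehyde directly and is specific for the alkyne over the vinyl and trisubstituted alkenes (the descriptor changes only because of priorities).

**Step 5**
Reactants: 7 (3R)-3-ethenyl-3,7-dimethyloct-6-enal; 8 1-(triphenylphosphoranylidene)propan-2-one
Product: 10 (3E,5S,6S)-5-chloro-6-ethenyl-6,10-dimethylundeca-3,9-dien-2-one, via chloro aldehyde 9 (not isolated)
Conditions: (2S,5S)-2,5-diphenylpyrrolidine (10 mol %), NCS (1.05 equiv), CH2Cl2, 0 °C; then 8 (1.3 equiv), 0 °C to rt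
Reagents that add atoms: N-chlorosuccinimide, O=C1CCC(=O)N1Cl
Why: Enamine-catalysed α-chlorination, in which a phenyl group of the C2-symmetric pyrrolidine blocks one face of the E-enamine so that chlorine enters from the other (catalyst control over the remote quaternary centre), should set the C–Cl stereocentre, and Wittig olefination with the stabilised ylide traps the labile α-chloro aldehyde as the E-enone before it can epimerise.

**Step 6**
Reactants: 10 (3E,5S,6S)-5-chloro-6-ethenyl-6,10-dimethylundeca-3,9-dien-2-one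
Product: 11 (5S,6S)-5-chloro-6-ethenyl-6,10-dimethylundec-9-en-2-one
Conditions: [(Ph3P)CuH]6 (0.4 equiv), H2O (5 equiv), THF, rt
Reagents that add atoms: none
Why: Copper hydride conjugate reduction (Stryker reduction) is selective for the enone C=C and should leave the isolated alkenes, the secondary chloride and both stereocentres untouched.

**Step 7**
Reactants: 11 (5S,6S)-5-chloro-6-ethenyl-6,10-dimethylundec-9-en-2-one; 12 methyl acetoacetate
Product: 13 methyl (6S,7S)-2-acetyl-6-chloro-7-ethenyl-3,7,11-trimethyldodeca-2,10-dienoate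
Conditions: 12 (2 equiv), TiCl4 (2 equiv), pyridine (4 equiv), THF, 0 °C to rt
Reagents that add atoms: none
Why: Knoevenagel condensation under TiCl4/pyridine (Lehnert conditions) of a methyl ketone with an acetoacetate installs the doubly activated tetrasubstituted alkene, whose E/Z ratio is irrelevant because this carbon becomes sp3 in step 9.

**Step 8**
Reactants: 13 methyl (6S,7S)-2-acetyl-6-chloro-7-ethenyl-3,7,11-trimethyldodeca-2,10-dienoate
Product: 14 methyl (6S,7S)-2-acetyl-6-chloro-3,7,11-trimethyl-7-(2-oxoethyl)dodeca-2,10-dienoate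
Conditions: PdCl2(PhCN)2 (12 mol %), CuCl2·2H2O (12 mol %), AgNO2 (6 mol %), O2 (1 atm), t-BuOH/MeNO2 15:1, rt
Reagents that add atoms: dioxygen, O=O
Why: Nitrite-modified aldehyde-selective Wacker oxidation of a terminal alkene should place oxygen on the terminal carbon, the neopentyl position disfavouring attack at the internal carbon, while the trisubstituted and tetrasubstituted alkenes are inert.

**Step 9**
Reactants: 14 methyl (6S,7S)-2-acetyl-6-chloro-3,7,11-trimethyl-7-(2-oxoethyl)dodeca-2,10-dienoate
Product: 17 methyl (1R,4aR,5S,6S,8aS)-6-chloro-5,8a-dimethyl-5-(4-methylpent-3-en-1-yl)-2-oxo-1,2,4a,5,6,7,8,8a-octahydronaphthalene-1-carboxylate, via Michael adduct 15 (not isolated), via aldol adduct 16 (not isolated)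
Conditions: (R)-2-[diphenyl(trimethylsilyloxy)methyl]pyrrolidine (20 mol %), 4-nitrobenzoic acid (20 mol %), toluene (0.02 M), 23 °C, then 50 °C in the same flask
Reagents that add atoms: none
Why: The secondary amine condenses only with the aldehyde (the ketone is hindered and part of the tetrasubstituted acceptor) to give the E-enamine, whose nucleophilic carbon (future C4a) adds 6-exo-trig to the doubly activated β-carbon (future C8a) of the alkylidene acetoacetate, closing ring A and creating the quaternary centre; the acetyl group then enolises towards its methyl carbon (future C3) and closes ring B onto the C4 iminium/aldehyde carbon by a 6-(enolendo)-exo-trig aldol (Mannich-type) addition, and loss of water gives the enone and returns the catalyst. The closest known reaction type is the amine-catalysed Robinson annulation of an aldehyde with a vinyl ketone or alkylidene 1,3-dicarbonyl compound (enamine Michael addition followed by aldol condensation), here run intramolecularly with matched polarity at both new bonds. C4a is set by the catalyst: the CPh2(OSiMe3) group of the (R)-pyrrolidine shields the Si face of the anti-enamine, so the acceptor should bond to the Re face. C8a is set by the chair-like transition state of ring A, in which the bulky alkylidene dicarbonyl unit and the enamine are both equatorial, so the C8a methyl becomes axial and trans to H-4a (the trans-decalin relationship); in this chair the C6 chlorine and the C5 side chain are equatorial, so the existing centres do not oppose the catalyst. The step needs chemoselective enamine formation (secured by the single aldehyde), conjugate rather than carbonyl addition of the enamine (only the acceptor β-carbon is within reach of a six-membered transition state) and one aldol regiochemistry (closure from C1 would give a cyclobutane, so only the methyl carbon can close). C1 remains epimerisable and should settle with the ester equatorial.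

**Step 10**
Reactants: 17 methyl (1R,4aR,5S,6S,8aS)-6-chloro-5,8a-dimethyl-5-(4-methylpent-3-en-1-yl)-2-oxo-1,2,4a,5,6,7,8,8a-octahydronaphthalene-1-carboxylate
Product: 18 methyl (1R,4aR,5S,6S,8aS)-6-chloro-5,8a-dimethyl-5-(4-methylpent-3-en-1-yl)-2-oxodecahydronaphthalene-1-carboxylate
Conditions: H2 (1 atm), RhCl(PPh3)3 (5 mol %), benzene/EtOH 1:1, rt
Reagents that add atoms: none
Why: Homogeneous hydrogenation with RhCl(PPh3)3 should reduce the cis-disubstituted conjugated alkene and leave the trisubstituted side-chain alkene and the C–Cl bond intact, and it avoids hydride reagents that would only deprotonate the acidic β-keto ester.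

**Step 11**
Reactants: 18 methyl (1R,4aR,5S,6S,8aS)-6-chloro-5,8a-dimethyl-5-(4-methylpent-3-en-1-yl)-2-oxodecahydronaphthalene-1-carboxylate
Product: 19 methyl (1R,2S,4aR,5S,6S,8aS)-6-chloro-2-hydroxy-2,5,8a-trimethyl-5-(4-methylpent-3-en-1-yl)decahydronaphthalene-1-carboxylate
Conditions: MeMgCl (4 equiv), anhydrous CeCl3 (4 equiv), THF, −78 °C; aq NH4Cl
Reagents that add atoms: methylmagnesium chloride, C[Mg]Cl (transmetallated in the flask to methylcerium dichloride, C[Ce](Cl)Cl)
Why: Organocerium 1,2-addition (weakly basic, strongly oxophilic, the reagent class used for enolisable 1,3-dicarbonyl compounds) to the chelated keto form with the ester equatorial should deliver methyl equatorially from the α face, because axial approach is blocked by the syn-axial C8a methyl, giving the axial β-hydroxyl cis to the ester while C1 keeps its equatorial ester.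

**Compound list**

1 | geraniol, (2E)-3,7-dimethylocta-2,6-dien-1-ol | CC(C)=CCC/C(C)=C/CO | starting material
2 | geranyl diethyl phosphate | CC(C)=CCC/C(C)=C/COP(=O)(OCC)OCC | intermediate
3 | ethynyltrimethylsilane | C#C[Si](C)(C)C | starting material
4 | diisobutyl[(trimethylsilyl)ethynyl]aluminium | CC(C)C[Al](CC(C)C)C#C[Si](C)(C)C | intermediate
5 | [(3S)-3-ethenyl-3,7-dimethyloct-6-en-1-yn-1-yl]trimethylsilane | C[Si](C)(C)C#C[C@@](C)(CCC=C(C)C)C=C | intermediate
6 | (3S)-3-ethenyl-3,7-dimethyloct-6-en-1-yne | C#C[C@@](C)(CCC=C(C)C)C=C | intermediate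
7 | (3R)-3-ethenyl-3,7-dimethyloct-6-enal | O=CC[C@@](C)(CCC=C(C)C)C=C | intermediate
8 | 1-(triphenylphosphoranylidene)propan-2-one | CC(=O)C=P(c1ccccc1)(c1ccccc1)c1ccccc1 | starting material
9 | (2R,3S)-2-chloro-3-ethenyl-3,7-dimethyloct-6-enal | O=C[C@H](Cl)[C@@](C)(CCC=C(C)C)C=C | intermediate
10 | (3E,5S,6S)-5-chloro-6-ethenyl-6,10-dimethylundeca-3,9-dien-2-one | CC(=O)/C=C/[C@H](Cl)[C@@](C)(CCC=C(C)C)C=C | intermediate
11 | (5S,6S)-5-chloro-6-ethenyl-6,10-dimethylundec-9-en-2-one | CC(=O)CC[C@H](Cl)[C@@](C)(CCC=C(C)C)C=C | intermediate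
12 | methyl acetoacetate (methyl 3-oxobutanoate) | COC(=O)CC(C)=O | starting material
13 | methyl (6S,7S)-2-acetyl-6-chloro-7-ethenyl-3,7,11-trimethyldodeca-2,10-dienoate (E/Z mixture at C2=C3, used as such) | COC(=O)C(C(C)=O)=C(C)CC[C@H](Cl)[C@@](C)(CCC=C(C)C)C=C | intermediate
14 | methyl (6S,7S)-2-acetyl-6-chloro-3,7,11-trimethyl-7-(2-oxoethyl)dodeca-2,10-dienoate (E/Z mixture at C2=C3) | COC(=O)C(C(C)=O)=C(C)CC[C@H](Cl)[C@@](C)(CCC=C(C)C)CC=O | intermediate
15 | methyl 2-[(1S,2R,3S,4S)-4-chloro-2-formyl-1,3-dimethyl-3-(4-methylpent-3-en-1-yl)cyclohexyl]-3-oxobutanoate (C2 of the butanoate epimerisable) | COC(=O)C(C(C)=O)[C@@]1(C)CC[C@H](Cl)[C@@](C)(CCC=C(C)C)[C@@H]1C=O | intermediate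
16 | methyl (4aR,5S,6S,8aS)-6-chloro-4-hydroxy-5,8a-dimethyl-5-(4-methylpent-3-en-1-yl)-2-oxodecahydronaphthalene-1-carboxylate (C1 and C4 not defined, both lost or equilibrated) | COC(=O)C1[C@@]2(C)CC[C@H](Cl)[C@@](C)(CCC=C(C)C)[C@@H]2C(O)CC1=O | intermediate
17 | methyl (1R,4aR,5S,6S,8aS)-6-chloro-5,8a-dimethyl-5-(4-methylpent-3-en-1-yl)-2-oxo-1,2,4a,5,6,7,8,8a-octahydronaphthalene-1-carboxylate (C1 shown as the equatorial-ester epimer) | COC(=O)[C@@H]1[C@@]2(C)CC[C@H](Cl)[C@@](C)(CCC=C(C)C)[C@@H]2C=CC1=O | intermediate
18 | methyl (1R,4aR,5S,6S,8aS)-6-chloro-5,8a-dimethyl-5-(4-methylpent-3-en-1-yl)-2-oxodecahydronaphthalene-1-carboxylate | COC(=O)[C@@H]1[C@@]2(C)CC[C@H](Cl)[C@@](C)(CCC=C(C)C)[C@@H]2CCC1=O | intermediate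
19 | methyl (1R,2S,4aR,5S,6S,8aS)-6-chloro-2-hydroxy-2,5,8a-trimethyl-5-(4-methylpent-3-en-1-yl)decahydronaphthalene-1-carboxylate | COC(=O)[C@@H]1[C@@]2(C)CC[C@H](Cl)[C@@](C)(CCC=C(C)C)[C@@H]2CC[C@]1(C)O | target

**Step count and risks**

Total step count: 11. Longest linear sequence: 11 steps from geraniol (1).

**Step 9 (key step).** The bulky catalyst-bound enamine may add too slowly to the tetrasubstituted, deconjugation-prone acceptor, since the new bond joins a neopentyl carbon to a carbon that becomes quaternary. The Michael adduct may also rest as a cyclic hemiacetal or O,N-acetal instead of closing by aldol condensation, and heating may erode face selectivity. The fallback is a stoichiometric, stepwise Stork-type annulation that sets out from 14. Condensation with (R)-2-(methoxymethyl)pyrrolidine (1.1 equiv, 4 Å molecular sieves, benzene, rt) should give the smaller and more nucleophilic chiral enamine, methyl (6S,7S)-2-acetyl-6-chloro-7-{(E)-2-[(2R)-2-(methoxymethyl)pyrrolidin-1-yl]ethenyl}-3,7,11-trimethyldodeca-2,10-dienoate F1. This is cyclised thermally (MeCN, 23–60 °C) and hydrolysed with aqueous AcOH/NaOAc to the keto aldehyde 15. Acid-catalysed aldol condensation of 15 (p-TsOH·H2O, benzene, reflux, water separator) then returns to the route at 17.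

**Step 11.** Deprotonation of the β-keto ester may outrun carbonyl addition, returning 18 on work-up, or the tertiary alkoxide may fragment by retro-aldol on warming. The fallback removes the acidity by taking the ester temporarily to a protected primary alcohol; it sets out from 18 and returns at 19.
- LiAlH4 (THF, 0 °C) should give the diol (1S,4aR,5S,6S,8aS)-6-chloro-1-(hydroxymethyl)-5,8a-dimethyl-5-(4-methylpent-3-en-1-yl)decahydronaphthalen-2-ol F2.
- TBSCl/imidazole silylates the primary hydroxyl to give the mono-silyl ether F3.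
- Dess–Martin periodinane gives the non-acidic ketone F4.
- MeMgCl/CeCl3 (THF, −78 °C) adds equatorially, as in the main route, to give the tertiary alcohol F5.
- TBAF gives the diol F6.
- TEMPO/PhI(OAc)2, then NaClO2/NaH2PO4/2-methyl-2-butene, oxidises the primary alcohol to the hydroxy acid F7.
- Me3SiCHN2 in MeOH/toluene gives 19.

**Step 7.** Condensation of the ketone with the weakly nucleophilic titanium enolate of the acetoacetate may be slow, so that self-aldol of the methyl ketone or Lewis-acid-induced ionisation at the homoprenyl alkene competes. The fallback changes the electrophile to an oxocarbenium ion and sets out from 11. HC(OMe)3, MeOH and PPTS should give the dimethyl ketal (5S,6S)-5-chloro-6-ethenyl-2,2-dimethoxy-6,10-dimethylundec-9-ene F8. Mukaiyama-type addition of methyl 3-(trimethylsilyloxy)but-2-enoate (TMSOTf 10 mol %, CH2Cl2, −78 to 0 °C) gives the β-methoxy adduct methyl (6S,7S)-2-acetyl-6-chloro-7-ethenyl-3-methoxy-3,7,11-trimethyldodec-10-enoate F9. Loss of methanol (DBU, CH2Cl2, rt) returns to the route at 13.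

**Further compounds**

F1 | step 9 | methyl (6S,7S)-2-acetyl-6-chloro-7-{(E)-2-[(2R)-2-(methoxymethyl)pyrrolidin-1-yl]ethenyl}-3,7,11-trimethyldodeca-2,10-dienoate | COC(=O)C(C(C)=O)=C(C)CC[C@H](Cl)[C@@](C)(CCC=C(C)C)/C=C/N1CCC[C@@H]1COC
F2 | step 11 | (1S,4aR,5S,6S,8aS)-6-chloro-1-(hydroxymethyl)-5,8a-dimethyl-5-(4-methylpent-3-en-1-yl)decahydronaphthalen-2-ol (C2 epimers) | OC[C@@H]1[C@@]2(C)CC[C@H](Cl)[C@@](C)(CCC=C(C)C)[C@@H]2CCC1O
F3 | step 11 | (1S,4aR,5S,6S,8aS)-1-{[tert-butyl(dimethyl)silyl]oxymethyl}-6-chloro-5,8a-dimethyl-5-(4-methylpent-3-en-1-yl)decahydronaphthalen-2-ol (C2 epimers) | CC(C)(C)[Si](C)(C)OC[C@@H]1[C@@]2(C)CC[C@H](Cl)[C@@](C)(CCC=C(C)C)[C@@H]2CCC1O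
F4 | step 11 | (1S,4aR,5S,6S,8aS)-1-{[tert-butyl(dimethyl)silyl]oxymethyl}-6-chloro-5,8a-dimethyl-5-(4-methylpent-3-en-1-yl)octahydronaphthalen-2(1H)-one | CC(C)(C)[Si](C)(C)OC[C@@H]1[C@@]2(C)CC[C@H](Cl)[C@@](C)(CCC=C(C)C)[C@@H]2CCC1=O
F5 | step 11 | (1S,2S,4aR,5S,6S,8aS)-1-{[tert-butyl(dimethyl)silyl]oxymethyl}-6-chloro-2,5,8a-trimethyl-5-(4-methylpent-3-en-1-yl)decahydronaphthalen-2-ol | CC(C)(C)[Si](C)(C)OC[C@@H]1[C@@]2(C)CC[C@H](Cl)[C@@](C)(CCC=C(C)C)[C@@H]2CC[C@]1(C)O
F6 | step 11 | (1S,2S,4aR,5S,6S,8aS)-6-chloro-1-(hydroxymethyl)-2,5,8a-trimethyl-5-(4-methylpent-3-en-1-yl)decahydronaphthalen-2-ol | OC[C@@H]1[C@@]2(C)CC[C@H](Cl)[C@@](C)(CCC=C(C)C)[C@@H]2CC[C@]1(C)O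
F7 | step 11 | (1R,2S,4aR,5S,6S,8aS)-6-chloro-2-hydroxy-2,5,8a-trimethyl-5-(4-methylpent-3-en-1-yl)decahydronaphthalene-1-carboxylic acid | OC(=O)[C@@H]1[C@@]2(C)CC[C@H](Cl)[C@@](C)(CCC=C(C)C)[C@@H]2CC[C@]1(C)O
F8 | step 7 | (5S,6S)-5-chloro-6-ethenyl-2,2-dimethoxy-6,10-dimethylundec-9-ene | COC(C)(OC)CC[C@H](Cl)[C@@](C)(CCC=C(C)C)C=C
F9 | step 7 | methyl (6S,7S)-2-acetyl-6-chloro-7-ethenyl-3-methoxy-3,7,11-trimethyldodec-10-enoate (C2 and C3 not defined) | COC(=O)C(C(C)=O)C(C)(OC)CC[C@H](Cl)[C@@](C)(CCC=C(C)C)C=C
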